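The question for cedar is what share of its charge of starting material stands as target at the asked time, and the first thing to settle is whether the charge alters the pace.

| setting | larch | birch | oak | cedar |
|---|---|---|---|---|
| starting material | 0.400 M | 0.160 M | 0.400 M | 1.20 M |
| reagent | 0.800 M | 0.560 M | 0.800 M | 1.60 M |
| catalyst | 8.00 × 10⁻⁴ M | 8.00 × 10⁻⁴ M | 8.00 × 10⁻⁴ M | 8.00 × 10⁻⁴ M |
| target |  |  | 0.200 M |  |
| time |  |  |  | 6.4 min |

- larch run (time / min: [target] / M): 0.26: 0.0356; 0.41: 0.0526; 0.64: 0.0771; 1.0: 0.1148; 1.6: 0.1613; 2.6: 0.2152; 4.0: 0.2604; 6.4: 0.2903
- birch run (time / min: [target] / M): 0.26: 0.0113; 0.41: 0.0217; 0.64: 0.0307; 1.0: 0.0451; 1.6: 0.0638; 2.6: 0.0887; 4.0: 0.1081; 6.4: 0.1209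
- oak run (time / min: [target] / M): 0.26: 0.2343; 0.41: 0.2516; 0.64: 0.2753; 1.0: 0.3101; 1.6: 0.3539; 2.6: 0.4058; 4.0: 0.4428; 6.4: 0.4668

(scatter of a reading: 0.001 M)

1. target in the cedar run at 6.4 min, as a share of the starting material charged

- Overall: starting material + reagent -> target, with catalyst as catalyst.
- Constant volume, constant temperature.
- Bound and free are read together.

At the early end the readings show little of it: at 1.0 min larch holds 28.7% of its charge as target and birch 28.2%, although the larch charge is 2.50 times the birch charge and the reagent differs too, 0.800 M against 0.560 M. Early formation therefore reads as pseudo-first-order in starting material, which is the limiting reagent in larch, birch and cedar alike, and cedar starts with more reagent than larch.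

Does target brake the flask? Oak, seeded with 0.200 M of target, gains 0.0758 M between 0.26 min and 1.0 min against 0.0792 M in larch, a ratio of 0.957 as a reading.

Where, then, does the charge show? It shows late: at 6.4 min larch holds 72.6% of its charge as target and birch 75.6%, so larch, with the larger charge, ends lower. The difference in share per unit of charge, with the reagent differing as well, is 0.124 M⁻¹ as a reading, the charge penalty, of which the scatter of the birch reading is worth 0.0260 M⁻¹. Carried from larch across the extra 0.800 M of charge, it puts cedar at 62.6%, give or take 2.1 percentage points.

The forecast stands at 78.5%, higher than this reckoning, having read the runs as “a reversible reaction rather than strong product inhibition”.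

Cedar gives 61.6%.

    catalyst + reagent ⇌ catalyst-reagent complex, settled at all times (13.00 M⁻¹)
    catalyst-reagent complex + starting material → target + catalyst (492.0 M⁻¹ min⁻¹)
    target → decomposed product (0.02046 min⁻¹)
    2 starting material → homo dimer (0.1266 M⁻¹ min⁻¹)

Of these steps, homo dimer formation takes starting material at a fractional rate of twice its constant times the concentration, which at the start is 0.304 min⁻¹ in cedar, higher than the 0.101 min⁻¹ in larch. The charge penalty was 0.124 M⁻¹ from birch to larch, and from larch to cedar it reads 0.137 M⁻¹.

The readings were generated by integration for substances that don't exist; scatter was added.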